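A stall short of the charge is easily mistaken for a balance between substrate, partner and product. In the autumn run, the last reading of product is 0.229 M, less than the 0.600 M of substrate charged.

| setting | autumn | dusk | dawn | midnight | summer |
|---|---|---|---|---|---|
| substrate | 0.600 M | 0.300 M | 1.20 M | 0.600 M | 0.600 M |
| partner | 0.660 M | 0.360 M | 0.660 M | 0.330 M | 0.660 M |
| time |  |  |  |  | 220 min |

| autumn run: time / min | autumn run: [product] / M | dusk run: time / min | dusk run: [product] / M | dawn run: time / min | dawn run: [product] / M | midnight run: time / min | midnight run: [product] / M |
|---|---|---|---|---|---|---|---|
| 3.0 | 0.039 | 3.0 | 0.016 | 3.0 | 0.068 | 3.0 | 0.015 |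
| 5.1 | 0.057 | 5.1 | 0.023 | 5.1 | 0.108 | 5.1 | 0.042 |
| 8.8 | 0.086 | 8.8 | 0.028 | 8.8 | 0.158 | 8.8 | 0.067 |
| 15 | 0.146 | 15 | 0.046 | 15 | 0.229 | 15 | 0.093 |
| 26 | 0.167 | 26 | 0.066 | 26 | 0.307 | 26 | 0.116 |
| 44 | 0.208 | 44 | 0.093 | 44 | 0.345 | 44 | 0.138 |
| 75 | 0.229 | 75 | 0.089 | 75 | 0.343 | 75 | 0.146 |

(readings scatter by 0.005 M)

- Overall: substrate + partner -> product.
- Constant volume, constant temperature.
- A reading of a species includes what of it is bound.
- An order is taken over about fifteen percent of the charge, up and down.

- apparent order in [partner] of the starting rate, round the charge of the autumn run (the rate where two percent of its substrate have turned into product)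
- apparent order in [substrate] of the starting rate, round the charge of the autumn run (the rate where two percent of its substrate have turned into product) (one fixed amount of product, the same in the runs compared)
- product in the summer run at 220 min, as a share of the substrate charged

1. In the flask: the summer flask holds the autumn charge, so the autumn readings describe it.

2. The clock: the stall time τ is 20.5 min in the autumn run: the last reading over the early rate, which is the second reading divided by its time.

3. Across runs: τ is 16.2 min at dawn, 17.7 min at midnight and 19.7 min at dusk, while the early rate of the dawn run is 4.70 times that of the dusk run. The stop therefore behaves like a clock.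

4. On return: 220 min is 10.7 stall times. Taking the autumn rise as a plateau approach, 2.57% of it remained at the last reading. This reckoning puts summer product at 0.235 M, or 39.2% of the substrate.

5. Not to touch: the partner balance. Every reading is of product, so partner in hand is not read, and charged partner minus product is a subtraction, not a measurement.

6. The forecast gives 39.5%, slightly above this reckoning, with orders 0.45 in partner and 0.93 in substrate; it says “so this looks like equilibrium, though catalyst death would fit nearly as well”.

The summer flask gives 38.8%, with orders 0.54 and 1.0.

    substrate ⇌ intermediate (0.3126 /min, 3.798 /min)
    intermediate + partner → product (1.920 /M/min)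
    2 partner ⇌ idle reagent dimer, settled at all times (10.30 /M)
    2 partner → lost reagent (0.7560 /M/min)

The summer stall comes mainly from a loss of partner, not a balance: without the step from two partner to lost reagent, the summer share rises from 38.8% to 92.1%. Where idle reagent dimer outweighs free partner, the loss step by itself takes total partner down with a time equal to the dimer constant over the loss constant, 13.6 min, which contains no charge, against the autumn τ of 20.5 min. In the dusk run, τ and the last reading put product equal to a quarter of the substrate charged at 36.5 min, and the dusk flask reaches it at 31.6 min.

The numbers in the tables are calculated from invented constants.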